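**Retrosynthetic overview**
- The C3 carbinol is set last by Corey–Bakshi–Shibata reduction of a 2,2-dimethylchroman-3-one.
- The key C4–C4a bond comes from an α-oxo gold carbene (an electrophilic ketone α-carbon, i.e. an enolonium equivalent) attacking the electron-rich arene. This joins an arene carbon and a ketone α-carbon, both normally nucleophilic; the carbene is made by N-oxide oxidation of an aryl 1,1-dimethylpropargyl ether.
- The propargyl ether comes from mirror-symmetric 4-prenylpinosylvin. The prenyl group blocks one ortho position, so ring closure can only occur next to the styryl group.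
- 4-Prenylpinosylvin comes from 4-bromo-3,5-dimethoxybenzaldehyde by Horner–Wadsworth–Emmons olefination, Br–Li exchange/copper-mediated prenylation, and demethylation.
- Ring order: both benzene rings are bought; the dihydropyran ring is the only ring built, closed in step 5.

Assumption: 4-bromo-3,5-dimethoxybenzaldehyde is accepted as an inexpensive catalogue starting material; the single stereocenter (chroman C3) is R as read from the SMILES.

**Step 1**
Reactants: 1 4-bromo-3,5-dimethoxybenzaldehyde; 2 diethyl benzylphosphonate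
Product: 3 (E)-4-bromo-3,5-dimethoxystilbene
Conditions: KOtBu, THF, 0 °C → rt
Reagents that add atoms: diethyl benzylphosphonate (2), CCOP(=O)(OCC)Cc1ccccc1
Why: Horner–Wadsworth–Emmons olefination of an aromatic aldehyde with a benzylphosphonate anion is under thermodynamic control and gives the (E)-stilbene almost exclusively, with the aryl bromide and methyl ethers inert.

**Step 2**
Reactants: 3 (E)-4-bromo-3,5-dimethoxystilbene; 4 prenyl bromide (1-bromo-3-methylbut-2-ene)
Product: 7 (E)-3,5-dimethoxy-4-(3-methylbut-2-enyl)stilbene, via aryllithium 5 (not isolated), via arylcopper 6 (not isolated)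
Conditions: n-BuLi, THF, −78 °C; CuBr·SMe2 (1.1 equiv), −78 → −40 °C; prenyl bromide, → rt
Reagents that add atoms: prenyl bromide (4), CC(C)=CCBr
Why: Halogen–lithium exchange at a bromide flanked by two chelating methoxy groups is much faster at −78 °C than carbolithiation of the stilbene, and the derived arylcopper undergoes SN2 allylic substitution on prenyl bromide to place the linear prenyl group exactly between the two oxygens.

**Step 3**
Reactants: 7 (E)-3,5-dimethoxy-4-(3-methylbut-2-enyl)stilbene
Product: 8 (E)-4-(3-methylbut-2-enyl)stilbene-3,5-diol (4-prenylpinosylvin)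
Conditions: MeMgI (8 equiv), neat (Et2O stripped), 160 °C, 1 h; then sat. aq NH4Cl, 0 °C
Reagents that add atoms: none
Why: Grignard-fusion cleavage of aryl methyl ethers is non-acidic, so both phenols are released without the chroman-forming cyclisation of the ortho-prenyl group that BBr3 or HBr would cause, as in the classical demethylation of terpenyl-resorcinol dimethyl ethers.

**Step 4**
Reactants: 8 (E)-4-(3-methylbut-2-enyl)stilbene-3,5-diol; 9 3-chloro-3-methylbut-1-yne
Product: 10 3-[(2-methylbut-3-yn-2-yl)oxy]-2-(3-methylbut-2-enyl)-5-[(E)-2-phenylethenyl]phenol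
Conditions: 9 (1.0 equiv), CuCl2·2H2O (1 mol %), DBU (1.2 equiv), MeCN, 0 °C → rt; recovered 8 recycled
Reagents that add atoms: 3-chloro-3-methylbut-1-yne (9), C#CC(C)(C)Cl
Why: Copper-catalysed propargylic etherification (copper acetylide/allenylidene from the tertiary chloride, attacked at oxygen by the phenoxide) gives the tertiary aryl propargyl ether, and because 8 is mirror-symmetric the mono-ether is a single isomer, formed statistically (about half) alongside bis-ether and recyclable diol.

**Step 5**
Reactants: 10 3-[(2-methylbut-3-yn-2-yl)oxy]-2-(3-methylbut-2-enyl)-5-[(E)-2-phenylethenyl]phenol; 11 2,6-dichloropyridine N-oxide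
Product: 13 7-hydroxy-2,2-dimethyl-8-(3-methylbut-2-enyl)-5-[(E)-2-phenylethenyl]chroman-3-one, via α-oxo gold carbene 12 (not isolated)
Conditions: Me4tBuXPhosAuNTf2 (5 mol %), 11 (1.3 equiv), ClCH2CH2Cl, rt
Reagents that add atoms: 2,6-dichloropyridine N-oxide (11), [O-][n+]1c(Cl)cccc1Cl
Why: Gold-catalysed alkyne oxidation transfers the N-oxide oxygen to the internal alkyne carbon to give α-oxo gold carbene 12, whose electrophilic ketone α-carbon is captured in a six-membered intramolecular Friedel–Crafts alkylation by the only free ortho carbon (para to the free OH), a known route from aryl propargyl ethers to chroman-3-ones that forms no stereocenter.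

**Step 6**
Reactants: 13 7-hydroxy-2,2-dimethyl-8-(3-methylbut-2-enyl)-5-[(E)-2-phenylethenyl]chroman-3-one
Product: 14 (3R)-2,2-dimethyl-8-(3-methylbut-2-enyl)-5-[(E)-2-phenylethenyl]chroman-3,7-diol
Conditions: (S)-2-methyl-CBS-oxazaborolidine (0.5 equiv), catecholborane (3 equiv), toluene/CH2Cl2, −78 → −20 °C; then MeOH, pH 7 buffer
Reagents that add atoms: none
Why: In the Corey–Bakshi–Shibata reduction the ketone binds the oxazaborolidine with the quaternary C2 side as the large group and the benzylic CH2 as the small group, so hydride is delivered in the same sense as acetophenone → (R)-1-phenylethanol with the (S)-catalyst, giving the (3R)-alcohol, while catecholborane at low temperature leaves the prenyl and stilbene alkenes untouched.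

**Compound list**
1 | 4-bromo-3,5-dimethoxybenzaldehyde | COc1cc(C=O)cc(OC)c1Br | starting material
2 | diethyl benzylphosphonate | CCOP(=O)(OCC)Cc1ccccc1 | starting material
3 | (E)-4-bromo-3,5-dimethoxystilbene | COc1cc(/C=C/c2ccccc2)cc(OC)c1Br | intermediate
4 | prenyl bromide (1-bromo-3-methylbut-2-ene) | CC(C)=CCBr | starting material
5 | aryllithium, 2,6-dimethoxy-4-[(E)-2-phenylethenyl]phenyllithium (not isolated) | COc1cc(/C=C/c2ccccc2)cc(OC)c1[Li] | intermediate
6 | arylcopper, 2,6-dimethoxy-4-[(E)-2-phenylethenyl]phenylcopper (not isolated) | COc1cc(/C=C/c2ccccc2)cc(OC)c1[Cu] | intermediate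
7 | (E)-3,5-dimethoxy-4-(3-methylbut-2-enyl)stilbene | COc1cc(/C=C/c2ccccc2)cc(OC)c1CC=C(C)C | intermediate
8 | (E)-4-(3-methylbut-2-enyl)stilbene-3,5-diol (4-prenylpinosylvin) | CC(C)=CCc1c(O)cc(/C=C/c2ccccc2)cc1O | intermediate
9 | 3-chloro-3-methylbut-1-yne | C#CC(C)(C)Cl | starting material
10 | 3-[(2-methylbut-3-yn-2-yl)oxy]-2-(3-methylbut-2-enyl)-5-[(E)-2-phenylethenyl]phenol | CC(C)=CCc1c(O)cc(/C=C/c2ccccc2)cc1OC(C)(C)C#C | intermediate
11 | 2,6-dichloropyridine N-oxide | [O-][n+]1c(Cl)cccc1Cl | starting material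
12 | α-oxo gold carbene, ArO–CMe2–C(=O)–CH=Au[Me4tBuXPhos] NTf2 salt, where Me4tBuXPhos is 2-(di-tert-butylphosphino)-3,4,5,6-tetramethyl-2′,4′,6′-triisopropylbiphenyl (not isolated) | CC(C)=CCc1c(O)cc(/C=C/c2ccccc2)cc1OC(C)(C)C(=O)C=[Au][P+](C(C)(C)C)(C(C)(C)C)c1c(C)c(C)c(C)c(C)c1-c1c(C(C)C)cc(C(C)C)cc1C(C)C.[N-](S(=O)(=O)C(F)(F)F)S(=O)(=O)C(F)(F)F | intermediate
13 | 7-hydroxy-2,2-dimethyl-8-(3-methylbut-2-enyl)-5-[(E)-2-phenylethenyl]chroman-3-one | CC(C)=CCc1c(O)cc(/C=C/c2ccccc2)c2c1OC(C)(C)C(=O)C2 | intermediate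
14 | (3R)-2,2-dimethyl-8-(3-methylbut-2-enyl)-5-[(E)-2-phenylethenyl]chroman-3,7-diol | CC(C)=CCc1c(O)cc(/C=C/c2ccccc2)c2c1OC(C)(C)[C@H](O)C2 | target

**Totals**
Total step count: 6. Longest linear sequence: 6 steps (1 → 3 → 7 → 8 → 10 → 13 → 14).

**Steps most likely to fail, with fallbacks**

Step 5 (gold oxidation/cyclisation). The tertiary propargylic C–O bond may ionise, hydroarylation to the 2H-chromene may compete, and the free phenol or the prenyl alkene may intercept the carbene or cyclise under trace acid. The fallback sets out from 10 and comes back to the route at 14. Heating 10 in N,N-diethylaniline at 160 °C triggers the aryl propargyl ether Claisen cascade, which can only use the one free ortho carbon and gives (E)-2,2-dimethyl-8-(3-methylbut-2-enyl)-5-(2-phenylethenyl)-2H-chromen-7-ol F1. Jacobsen epoxidation of the cis chromene double bond, the privileged substrate class for this catalyst, is run with [(R,R)-N,N′-bis(3,5-di-tert-butylsalicylidene)cyclohexane-1,2-diamine]MnCl, mCPBA and N-methylmorpholine N-oxide in CH2Cl2 at −78 °C. It gives (3R,4R)-3,4-epoxy-2,2-dimethyl-8-(3-methylbut-2-enyl)-5-[(E)-2-phenylethenyl]chroman-7-ol F2. LiAlH4 in THF at 0 °C then delivers hydride to the benzylic C4 with C3 untouched, giving 14.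

Step 3 (double demethylation in a Grignard melt). The second ether cleavage may stall, or the stilbene/prenyl unit may suffer at 160 °C. The fallback sets out from 7 and comes back at 14; it costs one extra step but removes both the melt and the statistical etherification of step 4. NaSEt (3 equiv) in DMF at 140 °C stops cleanly after one demethylation, because the phenoxide formed deactivates the second ether, giving (E)-3-methoxy-2-(3-methylbut-2-enyl)-5-(2-phenylethenyl)phenol F3. Etherification with 9 under the step 4 conditions then needs no statistics and gives the propargyl ether 1-methoxy-3-[(2-methylbut-3-yn-2-yl)oxy]-2-(3-methylbut-2-enyl)-5-[(E)-2-phenylethenyl]benzene F4. Gold-catalysed oxidation with 11 as in step 5, now without a free phenol, gives 7-methoxy-2,2-dimethyl-8-(3-methylbut-2-enyl)-5-[(E)-2-phenylethenyl]chroman-3-one F5. Reduction as in step 6 gives (3R)-7-methoxy-2,2-dimethyl-8-(3-methylbut-2-enyl)-5-[(E)-2-phenylethenyl]chroman-3-ol F6. A single thiolate demethylation (NaSEt, DMF, 140 °C) then gives 14.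

Step 6 (enantioselective reduction). The free phenol ties up boron, and the α-aryloxy oxygen may erode facial control. The fallback sets out from 13 and comes back at 14. NaBH4 in MeOH at 0 °C gives the racemic alcohol 2,2-dimethyl-8-(3-methylbut-2-enyl)-5-[(E)-2-phenylethenyl]chroman-3,7-diol F7. Preparative chromatography on an amylose tris(3,5-dimethylphenylcarbamate) stationary phase separates 14 from the (S)-enantiomer (3S)-2,2-dimethyl-8-(3-methylbut-2-enyl)-5-[(E)-2-phenylethenyl]chroman-3,7-diol F8, which is set aside.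

**Further compounds**
F1 | step 5 | (E)-2,2-dimethyl-8-(3-methylbut-2-enyl)-5-(2-phenylethenyl)-2H-chromen-7-ol | CC(C)=CCc1c(O)cc(/C=C/c2ccccc2)c2c1OC(C)(C)C=C2
F2 | step 5 | (3R,4R)-3,4-epoxy-2,2-dimethyl-8-(3-methylbut-2-enyl)-5-[(E)-2-phenylethenyl]chroman-7-ol | CC(C)=CCc1c(O)cc(/C=C/c2ccccc2)c2c1OC(C)(C)[C@@H]3O[C@@H]32
F3 | step 3 | (E)-3-methoxy-2-(3-methylbut-2-enyl)-5-(2-phenylethenyl)phenol | COc1cc(/C=C/c2ccccc2)cc(O)c1CC=C(C)C
F4 | step 3 | 1-methoxy-3-[(2-methylbut-3-yn-2-yl)oxy]-2-(3-methylbut-2-enyl)-5-[(E)-2-phenylethenyl]benzene | COc1cc(/C=C/c2ccccc2)cc(OC(C)(C)C#C)c1CC=C(C)C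
F5 | step 3 | 7-methoxy-2,2-dimethyl-8-(3-methylbut-2-enyl)-5-[(E)-2-phenylethenyl]chroman-3-one | COc1cc(/C=C/c2ccccc2)c2c(c1CC=C(C)C)OC(C)(C)C(=O)C2
F6 | step 3 | (3R)-7-methoxy-2,2-dimethyl-8-(3-methylbut-2-enyl)-5-[(E)-2-phenylethenyl]chroman-3-ol | COc1cc(/C=C/c2ccccc2)c2c(c1CC=C(C)C)OC(C)(C)[C@H](O)C2
F7 | step 6 | racemic 2,2-dimethyl-8-(3-methylbut-2-enyl)-5-[(E)-2-phenylethenyl]chroman-3,7-diol | CC(C)=CCc1c(O)cc(/C=C/c2ccccc2)c2c1OC(C)(C)C(O)C2
F8 | step 6 | (3S)-2,2-dimethyl-8-(3-methylbut-2-enyl)-5-[(E)-2-phenylethenyl]chroman-3,7-diol | CC(C)=CCc1c(O)cc(/C=C/c2ccccc2)c2c1OC(C)(C)[C@@H](O)C2
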